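**Plan**
- Target: 2-hydroxy-3-[(S)-2-acetoxypropyl]-5,6,8-trimethoxy-1,4-naphthoquinone. The retrosynthesis first removes the C2–O bond (back to the C2–H quinone via its 2,3-epoxide), then the O–CH3 bonds at C6 and C8.
- The benzo ring is then cut at C4a–C5 and C8–C8a. Its pattern (oxygen on C5, C6 and C8, the only hydrogen on C7) is that of a 1,1,3,4-tetraoxygenated butadiene, and the quinone ring C1–C4/C4a/C8a is a benzoquinone whose future C4a=C8a bond carries bromine as director and leaving group.
- The last cut is aryl–CH2, to ortho-lithiated 1,4-dimethoxybenzene and (S)-propylene oxide.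
- Forward: the chain is joined to the arene, the arene is oxidised to the bromoquinone (the later quinone ring), the benzo ring is annulated by Diels–Alder addition and aromatisation, then O-methylation and C2 oxygenation follow.
- Stereochemistry: the single S centre is bought with (S)-propylene oxide, which is opened at CH2, so no bond to that carbon is made or broken afterwards.

Key step: step 7

Remark: naphthalene positions are numbered as in the target throughout (C1 beside C2–OH, chain on C3, methoxy groups on C5, C6 and C8), also where lowest-locant rules would differ. Diene 11 is used as the mixture of geometric isomers that the silylation gives.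

**Route**

Step 1
Reactants: 1 1,4-dimethoxybenzene; 2 (S)-propylene oxide
Product: 4 (S)-1-(2,5-dimethoxyphenyl)propan-2-ol, via 2,5-dimethoxyphenyllithium 3 (not isolated)
Conditions: n-BuLi, TMEDA, THF, 0 °C; then 2, −78 °C → rt; H2O
Reagents that add atoms: none
Why: Directed ortho-lithiation of the hydroquinone dimethyl ether gives 3, which opens the epoxide by SN2 attack at the unsubstituted CH2, so the C–O bond of the stereocentre is never broken and the carbinol carbon keeps the S configuration of 2.

Step 2
Reactants: 4 (S)-1-(2,5-dimethoxyphenyl)propan-2-ol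
Product: 5 (S)-1-(2,5-dimethoxyphenyl)propan-2-yl acetate
Conditions: Ac2O, pyridine, DMAP (cat.), CH2Cl2, 0 °C → rt
Reagents that add atoms: acetic anhydride, CC(=O)OC(C)=O
Why: DMAP-catalysed acylation of an unhindered secondary alcohol touches only the O–H bond, so the S centre is retained.

Step 3
Reactants: 5 (S)-1-(2,5-dimethoxyphenyl)propan-2-yl acetate
Product: 6 (S)-1-(4-bromo-2,5-dimethoxyphenyl)propan-2-yl acetate
Conditions: NBS, MeCN, rt, dark
Reagents that add atoms: N-bromosuccinimide, O=C1CCC(=O)N1Br
Why: Electrophilic aromatic bromination with NBS in a polar solvent goes to the position para to the alkyl chain and ortho to a methoxy group, the most activated and least hindered site of a 2-alkyl-1,4-dimethoxybenzene, and without an initiator the benzylic radical pathway stays closed.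

Step 4
Reactants: 6 (S)-1-(4-bromo-2,5-dimethoxyphenyl)propan-2-yl acetate
Product: 7 2-bromo-5-[(S)-2-acetoxypropyl]-1,4-benzoquinone
Conditions: (NH4)2Ce(NO3)6, MeCN–H2O, 0 °C
Reagents that add atoms: water, O
Why: Oxidative demethylation of a hydroquinone dimethyl ether by cerium(IV) (CAN oxidation) gives the p-quinone, with water attacking the ring carbons of the oxidised arene and methanol leaving, under conditions to which the aryl bromide and the secondary acetate are inert.

Step 5
Reactants: 8 methyl 4-methoxyacetoacetate
Product: 9 methyl 4-methoxy-3-(trimethylsilyloxy)but-2-enoate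
Conditions: Me3SiCl, Et3N, toluene, rt; filtration under argon
Reagents that add atoms: chlorotrimethylsilane, C[Si](C)(C)Cl
Why: Soft enolisation and O-silylation of the β-ketoester (silyl enol ether formation) traps the conjugated enol as the 3-silyloxy enoate, the usual first stage of a 1,3-bis(silyloxy)diene synthesis.

Step 6
Reactants: 9 methyl 4-methoxy-3-(trimethylsilyloxy)but-2-enoate
Product: 11 1,4-dimethoxy-1,3-bis(trimethylsilyloxy)buta-1,3-diene, via lithium dienolate 10 (not isolated)
Conditions: LDA (commercial solution), THF, −78 °C; then Me3SiCl, −78 → 0 °C; hexane, filtration, used crude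
Reagents that add atoms: chlorotrimethylsilane, C[Si](C)(C)Cl
Why: Kinetic γ-deprotonation of the vinylogous ester by LDA gives the lithium dienolate 10, which is silylated on the ester oxygen (silyl ketene acetal formation) to the electron-rich diene.

Step 7
Reactants: 7 2-bromo-5-[(S)-2-acetoxypropyl]-1,4-benzoquinone; 11 1,4-dimethoxy-1,3-bis(trimethylsilyloxy)buta-1,3-diene
Product: 15 3-[(S)-2-acetoxypropyl]-6,8-dihydroxy-5-methoxy-1,4-naphthoquinone, via bromo cycloadduct 12 (not isolated), via 5,8-dihydronaphthoquinone acetal 13 (not isolated), via bis(trimethylsilyl) ether 14 (not isolated)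
Conditions: 11 (1.5–2 equiv), THF, −30 °C → rt; then 1 M HCl, THF, rt
Reagents that add atoms: none
Why: A polarised, probably asynchronous [4+2] cycloaddition of the electron-rich dienol ether 11 onto the electron-poor C(Br)=C(H) bond of 7 closes the six-membered carbocycle in the ordinary intermolecular Diels–Alder mode and makes C4a–C5 and C8–C8a, giving 12. Loss of HBr across C4a–C8a restores the quinone (13), 1,4-elimination of methanol (H-5 and the methoxy of the C8 mixed acetal) aromatises the new ring to 14 without any oxidant, and dilute acid frees the two phenols. The closest known chemistry is the annulation of halobenzoquinones and halonaphthoquinones with vinylketene acetals and 1,3-bis(silyloxy)dienes, followed by aromatisation in the same flask. The step needs site- and regioselectivity: the brominated double bond is the more electrophilic dienophile (the other carries the donor alkyl chain), and bromine polarises it so that the nucleophilic C4 terminus of the diene (the CH–OMe carbon) bonds to the bromine-free carbon and the ketene-acetal carbon to C–Br, which puts OMe on C5 beside C4 and the phenol on C8. The four sp3 centres of 12 are transient and vanish on aromatisation, so no stereocentre is created, facial selectivity is irrelevant and the remote S centre is untouched. Should the mixed acetal lose silanol instead of methanol, the C8 oxygen would simply arrive methylated, which step 8 does anyway.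

Step 8
Reactants: 15 3-[(S)-2-acetoxypropyl]-6,8-dihydroxy-5-methoxy-1,4-naphthoquinone
Product: 16 3-[(S)-2-acetoxypropyl]-5,6,8-trimethoxy-1,4-naphthoquinone
Conditions: MeI (excess), Ag2O, CHCl3, rt, dark
Reagents that add atoms: iodomethane, CI
Why: Purdie-type O-methylation with MeI on silver oxide is neutral and non-hydrolytic, so it should methylate the free C6 phenol and the hydrogen-bonded peri C8 phenol while leaving the acetate and the base-sensitive quinone intact.

Step 9
Reactants: 16 3-[(S)-2-acetoxypropyl]-5,6,8-trimethoxy-1,4-naphthoquinone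
Product: 17 3-[(S)-2-acetoxypropyl]-2,3-epoxy-5,6,8-trimethoxy-2,3-dihydro-1,4-naphthoquinone (both cis-epoxide diastereomers)
Conditions: 30% H2O2, Na2CO3 (cat.), THF–H2O, 0 °C, short reaction time
Reagents that add atoms: hydrogen peroxide, OO
Why: In this Weitz–Scheffer nucleophilic epoxidation hydroperoxide adds in conjugate fashion to the unsubstituted C2 of the electron-poor quinone double bond and the enolate closes onto O–O, giving the cis-fused epoxide from either face (the new centres at C2 and C3 are uncontrolled and both are destroyed in step 10), while the cold, brief, weakly basic medium should spare the acetate.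

Step 10
Reactants: 17 3-[(S)-2-acetoxypropyl]-2,3-epoxy-5,6,8-trimethoxy-2,3-dihydro-1,4-naphthoquinone
Product: 18 2-hydroxy-3-[(S)-2-acetoxypropyl]-5,6,8-trimethoxy-1,4-naphthoquinone (CNP0321270.1)
Conditions: conc. H2SO4 (2 equiv), AcOH, rt; then ice–water
Reagents that add atoms: none
Why: Acid-catalysed isomerisation of an α,β-epoxy ketone to the enolised 1,2-dicarbonyl, the classical conversion of 2-alkylnaphthoquinone oxides into 2-hydroxy-3-alkylnaphthoquinones, opens the protonated epoxide at the more substituted C3 and loses H-2 to give the hydroxyquinone, and acetic acid as solvent holds the secondary acetate in place.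

**Compound list**

1 | 1,4-dimethoxybenzene | COc1ccc(OC)cc1 | starting material
2 | (S)-propylene oxide [(S)-2-methyloxirane] | C[C@H]1CO1 | starting material
3 | 2,5-dimethoxyphenyllithium | [Li]c1cc(OC)ccc1OC | intermediate (not isolated)
4 | (S)-1-(2,5-dimethoxyphenyl)propan-2-ol | COc1ccc(OC)c(C[C@H](C)O)c1 | intermediate
5 | (S)-1-(2,5-dimethoxyphenyl)propan-2-yl acetate | COc1ccc(OC)c(C[C@H](C)OC(C)=O)c1 | intermediate
6 | (S)-1-(4-bromo-2,5-dimethoxyphenyl)propan-2-yl acetate | COc1cc(C[C@H](C)OC(C)=O)c(OC)cc1Br | intermediate
7 | 2-bromo-5-[(S)-2-acetoxypropyl]-1,4-benzoquinone | O=C1C=C(C[C@H](C)OC(C)=O)C(=O)C=C1Br | intermediate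
8 | methyl 4-methoxyacetoacetate (methyl 4-methoxy-3-oxobutanoate) | COCC(=O)CC(=O)OC | starting material
9 | methyl 4-methoxy-3-(trimethylsilyloxy)but-2-enoate | COCC(O[Si](C)(C)C)=CC(=O)OC | intermediate
10 | lithium 1,4-dimethoxy-3-(trimethylsilyloxy)buta-1,3-dien-1-olate | [Li+].[O-]C(OC)=CC(O[Si](C)(C)C)=COC | intermediate (not isolated)
11 | 1,4-dimethoxy-1,3-bis(trimethylsilyloxy)buta-1,3-diene (geometric mixture) | COC=C(O[Si](C)(C)C)C=C(OC)O[Si](C)(C)C | intermediate
12 | 3-[(S)-2-acetoxypropyl]-8a-bromo-5,8-dimethoxy-6,8-bis(trimethylsilyloxy)-4a,5,8,8a-tetrahydro-1,4-naphthoquinone (diastereomer mixture) | COC1C(O[Si](C)(C)C)=CC(OC)(O[Si](C)(C)C)C2(Br)C(=O)C=C(C[C@H](C)OC(C)=O)C(=O)C12 | intermediate (not isolated)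
13 | 3-[(S)-2-acetoxypropyl]-5,8-dimethoxy-6,8-bis(trimethylsilyloxy)-5,8-dihydro-1,4-naphthoquinone | COC1C(O[Si](C)(C)C)=CC(OC)(O[Si](C)(C)C)C2=C1C(=O)C(C[C@H](C)OC(C)=O)=CC2=O | intermediate (not isolated)
14 | 3-[(S)-2-acetoxypropyl]-5-methoxy-6,8-bis(trimethylsilyloxy)-1,4-naphthoquinone | COc1c(O[Si](C)(C)C)cc(O[Si](C)(C)C)c2c1C(=O)C(C[C@H](C)OC(C)=O)=CC2=O | intermediate (not isolated)
15 | 3-[(S)-2-acetoxypropyl]-6,8-dihydroxy-5-methoxy-1,4-naphthoquinone | COc1c(O)cc(O)c2c1C(=O)C(C[C@H](C)OC(C)=O)=CC2=O | intermediate
16 | 3-[(S)-2-acetoxypropyl]-5,6,8-trimethoxy-1,4-naphthoquinone | COc1cc(OC)c2c(c1OC)C(=O)C(C[C@H](C)OC(C)=O)=CC2=O | intermediate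
17 | 3-[(S)-2-acetoxypropyl]-2,3-epoxy-5,6,8-trimethoxy-2,3-dihydro-1,4-naphthoquinone (epoxide centres unassigned, mixture) | COc1cc(OC)c2c(c1OC)C(=O)C1(C[C@H](C)OC(C)=O)OC1C2=O | intermediate
18 | 2-hydroxy-3-[(S)-2-acetoxypropyl]-5,6,8-trimethoxy-1,4-naphthoquinone | COc1cc(OC)c2c(c1OC)C(=O)C(C[C@H](C)OC(C)=O)=C(O)C2=O | target

**Count**

Total steps: 10. Longest linear sequence: 8 (steps 1–4, then 7–10); the diene branch (steps 5–6) joins at step 7.

**Steps most likely to fail**

Step 7. The diene may be protodesilylated by the hydrogen bromide set free, the reaction may stop at a conjugate (Mukaiyama–Michael) adduct without ring closure, or the doubly silylated material may decompose before aromatisation. The fallback sets out from 8 and moves the C3 oxygen of the diene into a methyl enol ether, which is far less acid-labile. Trimethyl orthoformate and catalytic H2SO4 in methanol should convert 8 into methyl (E)-3,4-dimethoxybut-2-enoate F1. LDA and Me3SiCl in THF at −78 °C should then give the vinylketene acetal 1,3,4-trimethoxy-1-(trimethylsilyloxy)buta-1,3-diene F2. Cycloaddition of F2 with 7 under the conditions of step 7, with the same loss of HBr and methanol and an acidic work-up, should deliver 3-[(S)-2-acetoxypropyl]-8-hydroxy-5,6-dimethoxy-1,4-naphthoquinone F3. Its single peri phenol is methylated with MeI/Ag2O, and the route is rejoined at 16.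

Step 9. The acetate may be lost by perhydrolysis, or acetic acid may be eliminated after deprotonation of the vinylogously acidic side-chain CH2, which carries a β-acetoxy group. The fallback sets out from 16 and brings in the C2 oxygen under acidic conditions by Thiele–Winter acetoxylation. Ac2O with catalytic H2SO4 should add acetate to the only free quinone position and acetylate both hydroquinone oxygens, giving 1,2,4-triacetoxy-3-[(S)-2-acetoxypropyl]-5,6,8-trimethoxynaphthalene F4. The three aryl acetates are then cleaved in preference to the secondary alkyl acetate (NH4OAc, aqueous MeOH, rt), giving 3-[(S)-2-acetoxypropyl]-5,6,8-trimethoxynaphthalene-1,2,4-triol F5. Air oxidises F5 in the same flask, and the route is rejoined at 18, bypassing steps 9 and 10.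

Step 10. Under protic acid the acetate may be cleaved or may participate in the epoxide opening, and the electron-rich benzo ring may suffer demethylation at a peri position. The fallback sets out from 17 and uses base for the isomerisation, with the acetate given up on purpose. Aqueous NaOH, then dilute HCl, should effect the epoxydione to hydroxyquinone rearrangement and the saponification together, giving 2-hydroxy-3-[(S)-2-hydroxypropyl]-5,6,8-trimethoxy-1,4-naphthoquinone F6. Exhaustive acetylation (Ac2O, pyridine) should give 2-acetoxy-3-[(S)-2-acetoxypropyl]-5,6,8-trimethoxy-1,4-naphthoquinone F7. Its quinonyl acetate is a vinylogous anhydride and should be hydrolysed selectively by aqueous NaHCO3 in THF, which rejoins the route at 18.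

**Further compounds**

F1 | step 7 | methyl (E)-3,4-dimethoxybut-2-enoate | CO/C(COC)=C/C(=O)OC
F2 | step 7 | 1,3,4-trimethoxy-1-(trimethylsilyloxy)buta-1,3-diene | COC=C(OC)C=C(OC)O[Si](C)(C)C
F3 | step 7 | 3-[(S)-2-acetoxypropyl]-8-hydroxy-5,6-dimethoxy-1,4-naphthoquinone | COc1cc(O)c2c(c1OC)C(=O)C(C[C@H](C)OC(C)=O)=CC2=O
F4 | step 9 | 1,2,4-triacetoxy-3-[(S)-2-acetoxypropyl]-5,6,8-trimethoxynaphthalene | COc1cc(OC)c2c(c1OC)c(OC(C)=O)c(C[C@H](C)OC(C)=O)c(OC(C)=O)c2OC(C)=O
F5 | step 9 | 3-[(S)-2-acetoxypropyl]-5,6,8-trimethoxynaphthalene-1,2,4-triol | COc1cc(OC)c2c(c1OC)c(O)c(C[C@H](C)OC(C)=O)c(O)c2O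
F6 | step 10 | 2-hydroxy-3-[(S)-2-hydroxypropyl]-5,6,8-trimethoxy-1,4-naphthoquinone | COc1cc(OC)c2c(c1OC)C(=O)C(C[C@H](C)O)=C(O)C2=O
F7 | step 10 | 2-acetoxy-3-[(S)-2-acetoxypropyl]-5,6,8-trimethoxy-1,4-naphthoquinone | COc1cc(OC)c2c(c1OC)C(=O)C(C[C@H](C)OC(C)=O)=C(OC(C)=O)C2=O
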